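The O–C12(=O) unit of the five-membered C6–C7=C11–C12–O butenolide (germacrane numbering) is taken as one molecule of CO2, stitched across the Z-configured C11=C7–C6 allyl unit of the ten-membered ring. In one operation an alkenyllithium at C11 captures CO2 (C11–C12) and the resulting carboxylate displaces a C6 benzenesulfonate with inversion (O–C6). This closes the lactone and converts the threo epoxy alcohol array, which hydroxyl-directed epoxidation of the Z-C4=C5 alkene provides, into the erythro array of the target. The precursor is a bis-epoxy cyclodecane with a (Z)-bromoalkylidene at C7. Its geometry is inherited from mucobromic acid through a sacrificial 8,13-butenolide.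

Key step: step 11

Remark: the SMILES is read literally. In both oxiranes the two ring carbons are cis (derived from Z-alkenes), and the configuration is (1R,4S,5R,6R,8R,10S). C8 carries the methacrylate and C13 is the CH2OAc carbon.

Step 1
Reactants: 1 4-methylpent-4-en-1-ol
Product: 2 4-methylpent-4-en-1-yl N,N-diisopropylcarbamate
Conditions: i-Pr2NCOCl, Et3N, DMAP (cat.), CH2Cl2, reflux
Reagents that add atoms: N,N-diisopropylcarbamoyl chloride, CC(C)N(C(C)C)C(=O)Cl
Why: O-carbamoylation of the primary alcohol installs the directing and leaving group for the lithiation–borylation, and no stereocentre is formed.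

Step 2
Reactants: 2 4-methylpent-4-en-1-yl N,N-diisopropylcarbamate; 3 isopropenylboronic acid pinacol ester; 4 mucobromic acid
Product: 8 (5R)-3,4-dibromo-5-[(2Z)-2,6-dimethylhepta-2,6-dien-1-yl]furan-2(5H)-one, via (S)-α-lithiated carbamate 5 (not isolated), via (R)-allylboronate 6 (not isolated), via (2Z,4R,6Z)-hydroxy acid 7 (not isolated)
Conditions: s-BuLi, (−)-sparteine, Et2O, −78 °C; 3, −78 °C, then MgBr2·OEt2, reflux; 4 + Et3N, THF, 0 → 23 °C; 1 M HCl
Reagents that add atoms: none
Why: Sparteine-mediated lithiation–borylation (pro-S deprotonation, retentive borylation, invertive 1,2-shift of the isopropenyl group) should give the (R)-α-substituted methallylboronate, whose chair allylboration of the ring-opened formyl carboxylate of 4, with the α-chain axial next to the β-methyl group, transfers chirality to C8 (R) and sets the Z-C1=C10 alkene, and acid work-up lactonises the (Z)-hydroxy acid.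

Step 3
Reactants: 8 (5R)-3,4-dibromo-5-[(2Z)-2,6-dimethylhepta-2,6-dien-1-yl]furan-2(5H)-one
Product: 9 (5R)-3,4-dibromo-5-{[(2S,3R)-2-methyl-3-(3-methylbut-3-en-1-yl)oxiran-2-yl]methyl}furan-2(5H)-one
Conditions: D-fructose-derived Shi ketone (0.5 equiv), Oxone, NaHCO3, Bu4NHSO4, MeCN–DMM/aq Na2EDTA (pH ≈ 8), 0 °C
Reagents that add atoms: potassium peroxymonosulfate (Oxone), [K+].[O-]S(=O)(=O)OO
Why: In the Shi epoxidation the chiral dioxirane attacks the electron-rich trisubstituted alkene, in preference to the 1,1-disubstituted and the dibromo-enoate alkenes, through the spiro transition state, so that reagent control on the acyclic chain should give the cis-oxirane (1R,10S).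

Step 4
Reactants: 9 (5R)-3,4-dibromo-5-{[(2S,3R)-2-methyl-3-(3-methylbut-3-en-1-yl)oxiran-2-yl]methyl}furan-2(5H)-one
Product: 10 (5R)-3-bromo-5-{[(2S,3R)-2-methyl-3-(3-methylbut-3-en-1-yl)oxiran-2-yl]methyl}-4-(prop-2-enoyl)furan-2(5H)-one
Conditions: CO (3 bar), Bu3SnCH=CH2 (1.0 equiv), Pd2(dba)3 (cat.), AsPh3, THF, 50 °C
Reagents that add atoms: carbon monoxide, [C-]#[O+]; tributyl(vinyl)stannane, C=C[Sn](CCCC)(CCCC)CCCC
Why: In the carbonylative Stille coupling Pd(0) inserts selectively into the β C7–Br bond (a vinylogous acyl bromide, the known reactive site of 3,4-dibromofuran-2(5H)-ones), and CO insertion and vinyl transfer then bring in C6 and C5 while C11–Br and all stereocentres stay untouched.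

Step 5
Reactants: 10 (5R)-3-bromo-5-{[(2S,3R)-2-methyl-3-(3-methylbut-3-en-1-yl)oxiran-2-yl]methyl}-4-(prop-2-enoyl)furan-2(5H)-one
Product: 11 (5R)-3-bromo-4-[(1R)-1-hydroxyprop-2-en-1-yl]-5-{[(2S,3R)-2-methyl-3-(3-methylbut-3-en-1-yl)oxiran-2-yl]methyl}furan-2(5H)-one
Conditions: (S)-Me-CBS, catecholborane, toluene, −78 °C
Reagents that add atoms: none
Why: In the Corey–Bakshi–Shibata reduction the fully substituted C7 alkenyl group acts as the large and the vinyl group as the small substituent, so the (S)-catalyst should give the (6R)-alcohol by reagent control, and catecholborane at −78 °C spares the alkenes, the lactone and the oxirane.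

Step 6
Reactants: 11 (5R)-3-bromo-4-[(1R)-1-hydroxyprop-2-en-1-yl]-5-{[(2S,3R)-2-methyl-3-(3-methylbut-3-en-1-yl)oxiran-2-yl]methyl}furan-2(5H)-one
Product: 12 (1R,6R,8R,10S,4Z)-11-bromo-1,10-epoxy-6-hydroxy-12-norgermacra-4,7(11)-dien-13,8-olide
Conditions: Hoveyda–Grubbs II (10 mol %), 1,4-benzoquinone (cat.), toluene (1 mM), 80 °C
Reagents that add atoms: none
Why: Ring-closing metathesis initiates at the vinyl carbinol and closes onto the 1,1-disubstituted alkene, and in a ten-membered ring that already holds a cis-oxirane and the fused butenolide the less strained Z-C4=C5 alkene should form.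

Step 7
Reactants: 12 (1R,6R,8R,10S,4Z)-11-bromo-1,10-epoxy-6-hydroxy-12-norgermacra-4,7(11)-dien-13,8-olide
Product: 13 (1R,4S,5R,6S,8R,10S)-11-bromo-1,10:4,5-diepoxy-6-hydroxy-12-norgermacr-7(11)-en-13,8-olide
Conditions: mCPBA, NaHCO3, CH2Cl2, 0 °C
Reagents that add atoms: 3-chloroperoxybenzoic acid, OOC(=O)c1cccc(Cl)c1
Why: In this Henbest-type hydroxyl-directed epoxidation the A1,3 strain of the Z-alkene keeps H6 in the alkene plane, so hydrogen-bonded delivery on the hydroxyl face, which is also the peripheral face, should give the threo (4S,5R) cis-oxirane, and the electron-poor C7=C11 alkene is inert.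

Step 8
Reactants: 13 (1R,4S,5R,6S,8R,10S)-11-bromo-1,10:4,5-diepoxy-6-hydroxy-12-norgermacr-7(11)-en-13,8-olide
Product: 14 6-benzenesulfonate of 13, (1R,4S,5R,6S,8R,10S)
Conditions: PhSO2Cl, Et3N, Me3N·HCl (cat.), CH2Cl2, 0 °C
Reagents that add atoms: benzenesulfonyl chloride, O=S(=O)(Cl)c1ccccc1
Why: Amine-catalysed O-sulfonylation leaves the C6–O bond, and thus the (6S) configuration, untouched and gives a leaving group without acidic α-hydrogen.

Step 9
Reactants: 14 6-benzenesulfonate of 13
Product: 15 (1R,4S,5R,6S,8R,10S,7(11)Z)-11-bromo-1,10:4,5-diepoxy-8,13-dihydroxy-12-norgermacr-7(11)-en-6-yl benzenesulfonate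
Conditions: DIBAL-H (4 equiv), CH2Cl2, −78 → −20 °C; Rochelle salt
Reagents that add atoms: none
Why: 1,2-Reduction of the α-bromobutenolide via the lactol gives the 2-bromo-2-ene-1,4-diol with the ring-derived geometry (Br cis to C6), and sulfonate esters and trisubstituted oxiranes are not reduced at this temperature.

Step 10
Reactants: 15 (7(11)Z)-bromo diol benzenesulfonate
Product: 16 8,13-bis(triethylsilyl) ether of 15
Conditions: TESCl, imidazole, DMAP (cat.), CH2Cl2, 0 °C
Reagents that add atoms: chlorotriethylsilane, CC[Si](Cl)(CC)CC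
Why: Silyl ether formation masks both hydroxyls, so that no alkoxide or alkyl carbonate can compete with the carboxylate in step 11, and no stereocentre is affected.

Step 11
Reactants: 16 8,13-bis(triethylsilyl) ether of 15
Product: 19 (1R,4S,5R,6R,8R,10S)-1,10:4,5-diepoxy-8,13-bis(triethylsilyloxy)germacr-7(11)-en-12,6-olide, via C11 alkenyllithium 17 (not isolated), via lithium C12 carboxylate 18 (not isolated)
Conditions: t-BuLi (2.1 equiv), THF–Et2O–pentane, −90 °C, 10 min; CO2 (dry gas), −90 → −78 °C; DMPU, → 23 °C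
Reagents that add atoms: carbon dioxide, O=C=O
Why: Br/Li exchange with t-BuLi at −90 °C outruns attack on the sulfonate, oxiranes and silyl ethers as well as β-elimination of the C13 silyloxy group, and gives alkenyllithium 17 with retained alkene geometry, which adds to CO2 (C11–C12) to give carboxylate 18. On warming, the carboxylate oxygen, held cis to C6 by the C7=C11 alkene, displaces the allylic benzenesulfonate (O–C6) and closes the butenolide. The closest known reactions are the carboxylation of alkenyllithiums and the lactonisation of (Z)-4-halo- or 4-sulfonyloxy-2-enoates. The five-membered ring closes in the 5-exo-tet mode. C6 is the only stereocentre that changes: backside attack inverts the (6S)-sulfonate to the (6R)-lactone, so the threo array of step 7 becomes the erythro array of the target. The step needs 17 to spare the sulfonate and 18 to attack only C6: attack of 17 on sulfur or on C6 would require a strained endocyclic five- or three-membered transition state, the benzenesulfonate has no acidic α-hydrogen, the silylated C8–O lies trans to C12, and opening of the oxirane at C5 would be a slower 6-exo closure on a poorer leaving group.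

Step 12
Reactants: 19 (1R,4S,5R,6R,8R,10S)-1,10:4,5-diepoxy-8,13-bis(triethylsilyloxy)germacr-7(11)-en-12,6-olide
Product: 20 (1R,4S,5R,6R,8R,10S)-1,10:4,5-diepoxy-8,13-dihydroxygermacr-7(11)-en-12,6-olide
Conditions: Et3N·3HF, THF, 0 → 23 °C
Reagents that add atoms: none
Why: Fluoride-mediated desilylation under nearly neutral conditions removes both TES groups without opening the oxiranes or the butenolide.

Step 13
Reactants: 20 (1R,4S,5R,6R,8R,10S)-1,10:4,5-diepoxy-8,13-dihydroxygermacr-7(11)-en-12,6-olide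
Product: 21 (1R,4S,5R,6R,8R,10S)-13-acetoxy-1,10:4,5-diepoxy-8-hydroxygermacr-7(11)-en-12,6-olide
Conditions: AcCl (1.05 equiv), 2,4,6-collidine, CH2Cl2, −78 °C
Reagents that add atoms: acetyl chloride, CC(=O)Cl
Why: In this kinetically selective acylation at low temperature with a hindered pyridine base, the primary allylic C13 hydroxyl reacts much faster than the hindered secondary C8 hydroxyl.

Step 14
Reactants: 21 (1R,4S,5R,6R,8R,10S)-13-acetoxy-1,10:4,5-diepoxy-8-hydroxygermacr-7(11)-en-12,6-olide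
Product: 22 (1R,4S,5R,6R,8R,10S)-13-acetoxy-1,10:4,5-diepoxy-8-methacryloyloxygermacr-7(11)-en-12,6-olide (CNP0212980.1)
Conditions: methacrylic anhydride, DMAP, Et3N, CH2Cl2, 0 → 23 °C
Reagents that add atoms: methacrylic anhydride, C=C(C)C(=O)OC(=O)C(C)=C
Why: DMAP-catalysed (Steglich-type) acylation of the remaining C8 hydroxyl proceeds with retention and completes the target.

Compound list
1 | 4-methylpent-4-en-1-ol | C=C(C)CCCO | starting material
2 | 4-methylpent-4-en-1-yl N,N-diisopropylcarbamate | C=C(C)CCCOC(=O)N(C(C)C)C(C)C | intermediate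
3 | isopropenylboronic acid pinacol ester | C=C(C)B1OC(C)(C)C(C)(C)O1 | starting material
4 | mucobromic acid (3,4-dibromo-5-hydroxyfuran-2(5H)-one) | OC1OC(=O)C(Br)=C1Br | starting material
5 | (S)-1-lithio-4-methylpent-4-en-1-yl N,N-diisopropylcarbamate (sparteine complex) | [Li][C@@H](CCC(C)=C)OC(=O)N(C(C)C)C(C)C | intermediate
6 | (R)-2-(2,6-dimethylhepta-1,6-dien-3-yl)-4,4,5,5-tetramethyl-1,3,2-dioxaborolane | C=C(C)[C@@H](CCC(C)=C)B1OC(C)(C)C(C)(C)O1 | intermediate
7 | (2Z,4R,6Z)-2,3-dibromo-4-hydroxy-6,10-dimethylundeca-2,6,10-trienoic acid | OC(=O)/C(Br)=C(Br)\[C@H](O)C/C(C)=C\CCC(C)=C | intermediate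
8 | (5R)-3,4-dibromo-5-[(2Z)-2,6-dimethylhepta-2,6-dien-1-yl]furan-2(5H)-one | O=C1O[C@H](C/C(C)=C\CCC(C)=C)C(Br)=C1Br | intermediate
9 | (5R)-3,4-dibromo-5-{[(2S,3R)-2-methyl-3-(3-methylbut-3-en-1-yl)oxiran-2-yl]methyl}furan-2(5H)-one | O=C1O[C@H](C[C@]2(C)O[C@@H]2CCC(C)=C)C(Br)=C1Br | intermediate
10 | (5R)-3-bromo-5-{[(2S,3R)-2-methyl-3-(3-methylbut-3-en-1-yl)oxiran-2-yl]methyl}-4-(prop-2-enoyl)furan-2(5H)-one | O=C1O[C@H](C[C@]2(C)O[C@@H]2CCC(C)=C)C(C(=O)C=C)=C1Br | intermediate
11 | (5R)-3-bromo-4-[(1R)-1-hydroxyprop-2-en-1-yl]-5-{[(2S,3R)-2-methyl-3-(3-methylbut-3-en-1-yl)oxiran-2-yl]methyl}furan-2(5H)-one | O=C1O[C@H](C[C@]2(C)O[C@@H]2CCC(C)=C)C([C@H](O)C=C)=C1Br | intermediate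
12 | (1R,6R,8R,10S,4Z)-11-bromo-1,10-epoxy-6-hydroxy-12-norgermacra-4,7(11)-dien-13,8-olide | O=C1O[C@@H]2C[C@]3(C)O[C@@H]3CC/C(C)=C\[C@@H](O)C2=C1Br | intermediate
13 | (1R,4S,5R,6S,8R,10S)-11-bromo-1,10:4,5-diepoxy-6-hydroxy-12-norgermacr-7(11)-en-13,8-olide | O=C1O[C@@H]2C[C@]3(C)O[C@@H]3CC[C@]3(C)O[C@@H]3[C@@H](O)C2=C1Br | intermediate
14 | (1R,4S,5R,6S,8R,10S)-6-benzenesulfonyloxy-11-bromo-1,10:4,5-diepoxy-12-norgermacr-7(11)-en-13,8-olide | O=C1O[C@@H]2C[C@]3(C)O[C@@H]3CC[C@]3(C)O[C@@H]3[C@@H](OS(=O)(=O)c3ccccc3)C2=C1Br | intermediate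
15 | (1R,4S,5R,6S,8R,10S,7(11)Z)-11-bromo-1,10:4,5-diepoxy-8,13-dihydroxy-12-norgermacr-7(11)-en-6-yl benzenesulfonate | OC/C(Br)=C1\[C@H](O)C[C@]2(C)O[C@@H]2CC[C@]2(C)O[C@@H]2[C@H]1OS(=O)(=O)c1ccccc1 | intermediate
16 | 8,13-bis(triethylsilyl) ether of 15 | CC[Si](CC)(CC)OC/C(Br)=C1\[C@H](O[Si](CC)(CC)CC)C[C@]2(C)O[C@@H]2CC[C@]2(C)O[C@@H]2[C@H]1OS(=O)(=O)c1ccccc1 | intermediate
17 | C11 alkenyllithium from 16 (Li cis to C6) | CC[Si](CC)(CC)OC/C([Li])=C1\[C@H](O[Si](CC)(CC)CC)C[C@]2(C)O[C@@H]2CC[C@]2(C)O[C@@H]2[C@H]1OS(=O)(=O)c1ccccc1 | intermediate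
18 | lithium (7(11)Z)-6-benzenesulfonyloxy-1,10:4,5-diepoxy-8,13-bis(triethylsilyloxy)germacr-7(11)-en-12-oate | CC[Si](CC)(CC)OC/C(C(=O)[O-])=C1\[C@H](O[Si](CC)(CC)CC)C[C@]2(C)O[C@@H]2CC[C@]2(C)O[C@@H]2[C@H]1OS(=O)(=O)c1ccccc1.[Li+] | intermediate
19 | (1R,4S,5R,6R,8R,10S)-1,10:4,5-diepoxy-8,13-bis(triethylsilyloxy)germacr-7(11)-en-12,6-olide | CC[Si](CC)(CC)O[C@@H]1C[C@]2(C)O[C@@H]2CC[C@]2(C)O[C@@H]2[C@@H]2OC(=O)C(CO[Si](CC)(CC)CC)=C21 | intermediate
20 | (1R,4S,5R,6R,8R,10S)-1,10:4,5-diepoxy-8,13-dihydroxygermacr-7(11)-en-12,6-olide | O[C@@H]1C[C@]2(C)O[C@@H]2CC[C@]2(C)O[C@@H]2[C@@H]2OC(=O)C(CO)=C21 | intermediate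
21 | (1R,4S,5R,6R,8R,10S)-13-acetoxy-1,10:4,5-diepoxy-8-hydroxygermacr-7(11)-en-12,6-olide | O[C@@H]1C[C@]2(C)O[C@@H]2CC[C@]2(C)O[C@@H]2[C@@H]2OC(=O)C(COC(C)=O)=C21 | intermediate
22 | (1R,4S,5R,6R,8R,10S)-13-acetoxy-1,10:4,5-diepoxy-8-methacryloyloxygermacr-7(11)-en-12,6-olide (CNP0212980.1) | C=C(C)C(=O)O[C@@H]1C[C@]2(C)O[C@@H]2CC[C@]2(C)O[C@@H]2[C@@H]2OC(=O)C(COC(C)=O)=C21 | target

Total step count: 14. Longest linear sequence: 14 steps (1 → 22).

Steps most likely to fail

Step 11. The alkenyllithium may be consumed before it meets CO2, by proton transfer from or attack on the sulfonate, by O→C silyl migration, or by β-elimination of the C13 silyloxy group. The lithium carboxylate may also ionise the allylic sulfonate, so that C6 is scrambled. The fallback inverts C6 first and then closes the lactone by carbonylation, giving up the CO2 stitching. It sets out from 13. A Mitsunobu reaction with 4-nitrobenzoic acid (PPh3, DIAD) should give the inverted (6R)-4-nitrobenzoate F1. Excess DIBAL-H should cleave this ester and reduce the 8,13-lactone to the (6R)-6,8,13-triol F2. Palladium-catalysed carbonylative lactonisation of the (Z)-3-bromoallylic alcohol (CO, Pd(PPh3)4, Et3N, DMF) should engage only the C6 hydroxyl, the only one cis to C11, and comes back to the route at 20.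

Step 6. Oligomerisation, ruthenium hydride isomerisation of the vinyl carbinol, or poor control of the alkene geometry may defeat the closure of the ten-membered ring. The fallback closes the ring on the ketone, with an sp2 centre at C6, and sets C6 afterwards on the ring. It sets out from 10. Ring-closing metathesis of the acryloyl group with the 1,1-disubstituted alkene should give the macrocyclic (4Z)-dienone F3. CBS reduction with the (S)-catalyst and catecholborane comes back to the route at 12.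

Step 4. Direct vinyl transfer without CO insertion, a second coupling at C11–Br, or polymerisation of the acryloyl ketone may erode the coupling. The fallback sets out from 9. Nozaki–Hiyama–Kishi coupling of the β C7–Br bond with acrolein (CrCl2, NiCl2 cat., DMF) should give the C6-epimeric allylic alcohol F4. Dess–Martin oxidation comes back to the route at 10.

Further compounds
F1 | step 11 | (1R,4S,5R,6R,8R,10S)-11-bromo-1,10:4,5-diepoxy-6-(4-nitrobenzoyloxy)-12-norgermacr-7(11)-en-13,8-olide | O=C1O[C@@H]2C[C@]3(C)O[C@@H]3CC[C@]3(C)O[C@@H]3[C@H](OC(=O)c3ccc(cc3)[N+](=O)[O-])C2=C1Br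
F2 | step 11 | (1R,4S,5R,6R,8R,10S,7(11)Z)-11-bromo-1,10:4,5-diepoxy-12-norgermacr-7(11)-ene-6,8,13-triol | OC/C(Br)=C1\[C@H](O)C[C@]2(C)O[C@@H]2CC[C@]2(C)O[C@@H]2[C@@H]1O
F3 | step 6 | (1R,8R,10S,4Z)-11-bromo-1,10-epoxy-6-oxo-12-norgermacra-4,7(11)-dien-13,8-olide | O=C1O[C@@H]2C[C@]3(C)O[C@@H]3CC/C(C)=C\C(=O)C2=C1Br
F4 | step 4 | (5R)-3-bromo-4-(1-hydroxyprop-2-en-1-yl)-5-{[(2S,3R)-2-methyl-3-(3-methylbut-3-en-1-yl)oxiran-2-yl]methyl}furan-2(5H)-one, both C6 epimers | O=C1O[C@H](C[C@]2(C)O[C@@H]2CCC(C)=C)C(C(O)C=C)=C1Br
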